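## Retrosynthetic overview

1. The last C–C bond made is the central σ-bond of the (E,E)-diene: an alkenylalane, from Zr-catalysed methylalumination of 2-(but-3-ynyl)-1,3,3-trimethylcyclohexene, is coupled with the (E)-vinyl iodide of an (R)-2-methylchroman.
2. Enabling feature: in the cyclohexene, the C(CH3)2–CH2 edge (ring atoms C6–C5) is a masked isobutene that sits beside the tetrasubstituted C1=C2 bond. With one extra C3=C4 double bond and the exocyclic carbon on C1 held as an ester, this ring is the CO2-extrusion product of a 2-pyranone-3-carboxylate/isobutene [4+2] adduct.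
3. The key step therefore forms ring bonds C1–C6 and C4–C5 in one operation. The lactone bridge (temporary ring) leaves as CO2, the extra double bond is hydrogenated, and the activating ester becomes the first chain carbon (CH2OH, CH2Br, propargylation).
4. Chroman half: the only stereocentre (C2, R) is bought as methyl (R)-2-methylglycidate. A benzylic Grignard reagent opens it at CH2, a Pd-catalysed C–O coupling closes the pyran ring, and the ester is taken to the aldehyde and the (E)-vinyl iodide.
5. Order of ring formation: 2-pyranone (step 2, temporary), carbocycle (step 3), benzopyran (step 12); union in step 15, desilylation in step 16.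

Key step: step 3

Remark: C2 of the chroman is (R) (O1 > diene carbon > C3 > CH3). It is introduced with the enantiopure glycidic ester, is quaternary and never enolisable, and keeps the descriptor (R) in every chroman intermediate because the ranking of its four substituents does not change.

## Route

Step 1
Reactants: 1 dimethyl 2-(propan-2-ylidene)propanedioate (dimethyl isopropylidenemalonate); 2 N,N-dimethylformamide dimethyl acetal
Product: 3 dimethyl 2-[(3E)-4-(dimethylamino)but-3-en-2-ylidene]propanedioate
Conditions: 2 (1.5 equiv), DMF, 110 °C, MeOH distilled off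
Reagents that add atoms: none
Why: The methyl groups of the alkylidene malonate are vinylogously C–H acidic and condense with the amide acetal (aminomethylenation to a push–pull dienamine), the usual entry to 2-pyranone-3-carboxylates.

Step 2
Reactants: 3 dimethyl 2-[(3E)-4-(dimethylamino)but-3-en-2-ylidene]propanedioate
Product: 4 methyl 4-methyl-2-oxo-2H-pyran-3-carboxylate
Conditions: AcOH, aq. HCl (2 M), 80 °C
Reagents that add atoms: water, O
Why: Acid hydrolysis of the enamine gives the aldehyde/enol, whose oxygen closes onto the cis ester with loss of methanol (lactonisation to the 2-pyranone, as known for 5-aminopenta-2,4-dienoates).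

Step 3
Reactants: 4 methyl 4-methyl-2-oxo-2H-pyran-3-carboxylate; 5 2-methylprop-1-ene (isobutene)
Product: 7 methyl 2,6,6-trimethylcyclohexa-1,3-diene-1-carboxylate, via bridged lactone 6 (not isolated)
Conditions: 5 (10 equiv), toluene, BHT (cat.), sealed steel autoclave, 160 °C
Reagents that add atoms: none
Why: Inverse-electron-demand Diels–Alder reaction: the electron-poor diene C3=C4–C5=C6 of pyranone 4 takes up the electron-rich alkene 5 in one concerted, asynchronous [4+2] event that makes both ring bonds (pyranone C6–CH2 and pyranone C3–C(CH3)2) and gives bridged lactone 6, which at this temperature loses CO2 by retro-[4+2] to leave diene 7. The closest known reaction type is the cycloaddition of methyl 2-oxo-2H-pyran-3-carboxylate and of coumalate esters with alkenes, followed by CO2 extrusion to cyclohexa-1,3-dienes. The six-membered carbocycle is closed by intermolecular [4+2] cycloaddition, and no stereocentre has to be controlled, because 6 is racemic and 7 is achiral. The selectivity needed is regiochemical: the 3-ester and the lactone carbonyl put the largest LUMO coefficient at C6 and stabilise developing negative charge at C3 like a malonate, while isobutene has its largest HOMO coefficient at CH2 and stabilises positive charge at its tertiary carbon, so CH2 should bond to C6 first and the congested C3–C(CH3)2 bond should close late. The place of the tetrasubstituted double bond needs no control, since CO2 extrusion leaves the two double bonds where the pyranone had them and the quaternary C(CH3)2 carbon blocks aromatisation.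

Step 4
Reactants: 7 methyl 2,6,6-trimethylcyclohexa-1,3-diene-1-carboxylate
Product: 8 methyl 2,6,6-trimethylcyclohex-1-ene-1-carboxylate
Conditions: H2 (1 atm), RhCl(PPh3)3 (5 mol%), benzene/EtOH, rt
Reagents that add atoms: none
Why: Homogeneous hydrogenation with RhCl(PPh3)3 should reduce the cis-disubstituted C3=C4 bond by 1,2-addition and leave the tetrasubstituted, ester-conjugated C1=C2 bond untouched (chemoselective alkene hydrogenation).

Step 5
Reactants: 8 methyl 2,6,6-trimethylcyclohex-1-ene-1-carboxylate
Product: 9 (2,6,6-trimethylcyclohex-1-en-1-yl)methanol (β-cyclogeraniol)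
Conditions: LiAlH4, Et2O, 0 °C to rt
Reagents that add atoms: none
Why: Hydride reduction of the ester to the primary allylic alcohol; the tetrasubstituted alkene is inert to LiAlH4.

Step 6
Reactants: 9 (2,6,6-trimethylcyclohex-1-en-1-yl)methanol
Product: 10 2-(bromomethyl)-1,3,3-trimethylcyclohex-1-ene
Conditions: PBr3, pyridine (cat.), Et2O, −10 to 0 °C; used crude
Reagents that add atoms: phosphorus tribromide, BrP(Br)Br
Why: SN2 bromination of the primary allylic alcohol through its phosphite ester; allylic transposition is disfavoured because the other allyl terminus is fully substituted.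

Step 7
Reactants: 10 2-(bromomethyl)-1,3,3-trimethylcyclohex-1-ene; 11 trimethyl(prop-1-yn-1-yl)silane
Product: 13 trimethyl[4-(2,6,6-trimethylcyclohex-1-en-1-yl)but-1-yn-1-yl]silane, via propargyllithium 12 (not isolated)
Conditions: 11, n-BuLi, THF, −78 to −20 °C; then 10, −78 °C to rt
Reagents that add atoms: none
Why: SN2 alkylation of the primary allylic bromide by the propargylic lithium reagent of the silyl-capped propyne, a standard two-carbon-plus-alkyne homologation of allylic halides.

Step 8
Reactants: 13 trimethyl[4-(2,6,6-trimethylcyclohex-1-en-1-yl)but-1-yn-1-yl]silane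
Product: 14 2-(but-3-yn-1-yl)-1,3,3-trimethylcyclohex-1-ene
Conditions: K2CO3, MeOH, rt
Reagents that add atoms: none
Why: Base-catalysed methanolysis of the C(sp)–Si bond (protodesilylation) frees the terminal alkyne.

Step 9
Reactants: 15 4-bromo-3-methylphenol
Product: 16 (4-bromo-3-methylphenoxy)triisopropylsilane
Conditions: TIPSCl, imidazole, DMF, rt
Reagents that add atoms: triisopropylsilyl chloride, CC(C)[Si](Cl)(C(C)C)C(C)C
Why: O-silylation of the phenol; the bulky aryl silyl ether should survive the Grignard, carbonate base, hydride and organometallic steps and is removed by fluoride at the end.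

Step 10
Reactants: 16 (4-bromo-3-methylphenoxy)triisopropylsilane
Product: 17 [4-bromo-3-(bromomethyl)phenoxy]triisopropylsilane
Conditions: NBS, AIBN (cat.), PhCF3, 85 °C
Reagents that add atoms: N-bromosuccinimide, BrN1C(=O)CCC1=O
Why: Wohl–Ziegler radical bromination at the only benzylic position.

Step 11
Reactants: 17 [4-bromo-3-(bromomethyl)phenoxy]triisopropylsilane; 18 methyl (2R)-2-methyloxirane-2-carboxylate (methyl (R)-2-methylglycidate)
Product: 20 methyl (2R)-4-{2-bromo-5-[(triisopropylsilyl)oxy]phenyl}-2-hydroxy-2-methylbutanoate, via benzylmagnesium bromide 19 (not isolated)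
Conditions: Mg, Et2O, 0 °C (slow addition of 17); then CuI (copper iodide, 10 mol%), 18, THF, −40 to −20 °C; aq. NH4Cl
Reagents that add atoms: none
Why: Copper-catalysed SN2 opening of the 2,2-disubstituted epoxide at its CH2 carbon by the benzylic Grignard reagent (magnesium inserts into the benzylic C–Br bond far faster than into the aryl C–Br bond); the quaternary carbon is not touched, so the (R) configuration of 18 is carried over unchanged.

Step 12
Reactants: 20 methyl (2R)-4-{2-bromo-5-[(triisopropylsilyl)oxy]phenyl}-2-hydroxy-2-methylbutanoate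
Product: 21 methyl (2R)-2-methyl-6-[(triisopropylsilyl)oxy]-3,4-dihydro-2H-1-benzopyran-2-carboxylate
Conditions: Pd(OAc)2 (3 mol%), 2-(di-tert-butylphosphino)-1,1'-binaphthyl (4 mol%), Cs2CO3, toluene, 80 °C
Reagents that add atoms: none
Why: Intramolecular Pd-catalysed aryl C–O coupling (Buchwald–Hartwig etherification) closes the six-membered pyran ring; a tertiary alkoxide cannot undergo β-hydride elimination, and the stereocentre is retained because its C–O bond is not broken.

Step 13
Reactants: 21 methyl (2R)-2-methyl-6-[(triisopropylsilyl)oxy]-3,4-dihydro-2H-1-benzopyran-2-carboxylate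
Product: 22 (2R)-2-methyl-6-[(triisopropylsilyl)oxy]-3,4-dihydro-2H-1-benzopyran-2-carbaldehyde
Conditions: DIBAL-H (1.1 equiv), CH2Cl2, −78 °C; Rochelle salt
Reagents that add atoms: none
Why: Partial reduction of an α-alkoxy ester, whose chelated tetrahedral aluminium adduct is stable at −78 °C and gives the aldehyde on work-up; the aldehyde is non-enolisable, so C2 cannot epimerise.

Step 14
Reactants: 22 (2R)-2-methyl-6-[(triisopropylsilyl)oxy]-3,4-dihydro-2H-1-benzopyran-2-carbaldehyde
Product: 23 triisopropyl({(2R)-2-[(E)-2-iodoethenyl]-2-methyl-3,4-dihydro-2H-1-benzopyran-6-yl}oxy)silane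
Conditions: CrCl2 (6 equiv), CHI3 (2 equiv), THF/dioxane, 0 °C to rt
Reagents that add atoms: iodoform, IC(I)I
Why: Takai iodo-olefination with the geminal dichromium reagent made from CHI3 and divalent chromium, which should give the (E)-vinyl iodide selectively.

Step 15
Reactants: 14 2-(but-3-yn-1-yl)-1,3,3-trimethylcyclohex-1-ene; 23 triisopropyl({(2R)-2-[(E)-2-iodoethenyl]-2-methyl-3,4-dihydro-2H-1-benzopyran-6-yl}oxy)silane
Product: 25 triisopropyl({(2R)-2-methyl-2-[(1E,3E)-4-methyl-6-(2,6,6-trimethylcyclohex-1-en-1-yl)hexa-1,3-dien-1-yl]-3,4-dihydro-2H-1-benzopyran-6-yl}oxy)silane, via alkenylalane 24 (not isolated)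
Conditions: 14, Me3Al (2.5 equiv), Cp2ZrCl2 (0.25 equiv), CH2Cl2, 0 °C to rt; then THF, 23, ZnCl2 (20 mol%), Pd(PPh3)4 (5 mol%), rt
Reagents that add atoms: trimethylaluminium, C[Al](C)C
Why: Zr-catalysed syn-methylalumination of the terminal alkyne (Negishi carboalumination) puts CH3 on the internal carbon and fixes the E-trisubstituted alkene, and Pd-catalysed alkenyl–alkenyl cross-coupling with retention at both partners (Negishi coupling) should give the (E,E)-diene without touching C2.

Step 16
Reactants: 25 triisopropyl({(2R)-2-methyl-2-[(1E,3E)-4-methyl-6-(2,6,6-trimethylcyclohex-1-en-1-yl)hexa-1,3-dien-1-yl]-3,4-dihydro-2H-1-benzopyran-6-yl}oxy)silane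
Product: 26 (2R)-2-methyl-2-[(1E,3E)-4-methyl-6-(2,6,6-trimethylcyclohex-1-en-1-yl)hexa-1,3-dien-1-yl]-3,4-dihydro-2H-1-benzopyran-6-ol (target)
Conditions: TBAF (1.1 equiv), THF, 0 °C; aq. NH4Cl
Reagents that add atoms: none
Why: Fluoride cleavage of the aryl silyl ether under non-acidic conditions, which spares the acid-labile tertiary dienylic aryl ether and the diene.

## Compound list

1 | dimethyl 2-(propan-2-ylidene)propanedioate | COC(=O)C(=C(C)C)C(=O)OC | starting material
2 | N,N-dimethylformamide dimethyl acetal | COC(OC)N(C)C | starting material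
3 | dimethyl 2-[(3E)-4-(dimethylamino)but-3-en-2-ylidene]propanedioate | COC(=O)C(C(=O)OC)=C(C)/C=C/N(C)C | intermediate
4 | methyl 4-methyl-2-oxo-2H-pyran-3-carboxylate | COC(=O)C1=C(C)C=COC1=O | intermediate
5 | 2-methylprop-1-ene | CC(C)=C | starting material
6 | methyl 5,8,8-trimethyl-3-oxo-2-oxabicyclo[2.2.2]oct-5-ene-4-carboxylate (racemic) | COC(=O)C12C(=O)OC(C=C1C)CC2(C)C | intermediate (not isolated)
7 | methyl 2,6,6-trimethylcyclohexa-1,3-diene-1-carboxylate | COC(=O)C1=C(C)C=CCC1(C)C | intermediate
8 | methyl 2,6,6-trimethylcyclohex-1-ene-1-carboxylate | COC(=O)C1=C(C)CCCC1(C)C | intermediate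
9 | (2,6,6-trimethylcyclohex-1-en-1-yl)methanol | OCC1=C(C)CCCC1(C)C | intermediate
10 | 2-(bromomethyl)-1,3,3-trimethylcyclohex-1-ene | BrCC1=C(C)CCCC1(C)C | intermediate
11 | trimethyl(prop-1-yn-1-yl)silane | CC#C[Si](C)(C)C | starting material
12 | [3-(trimethylsilyl)prop-2-yn-1-yl]lithium | [Li]CC#C[Si](C)(C)C | intermediate (not isolated)
13 | trimethyl[4-(2,6,6-trimethylcyclohex-1-en-1-yl)but-1-yn-1-yl]silane | C[Si](C)(C)C#CCCC1=C(C)CCCC1(C)C | intermediate
14 | 2-(but-3-yn-1-yl)-1,3,3-trimethylcyclohex-1-ene | C#CCCC1=C(C)CCCC1(C)C | intermediate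
15 | 4-bromo-3-methylphenol | Cc1cc(O)ccc1Br | starting material
16 | (4-bromo-3-methylphenoxy)triisopropylsilane | Cc1cc(O[Si](C(C)C)(C(C)C)C(C)C)ccc1Br | intermediate
17 | [4-bromo-3-(bromomethyl)phenoxy]triisopropylsilane | BrCc1cc(O[Si](C(C)C)(C(C)C)C(C)C)ccc1Br | intermediate
18 | methyl (2R)-2-methyloxirane-2-carboxylate | COC(=O)[C@@]1(C)CO1 | starting material
19 | bromo{2-bromo-5-[(triisopropylsilyl)oxy]benzyl}magnesium | Br[Mg]Cc1cc(O[Si](C(C)C)(C(C)C)C(C)C)ccc1Br | intermediate (not isolated)
20 | methyl (2R)-4-{2-bromo-5-[(triisopropylsilyl)oxy]phenyl}-2-hydroxy-2-methylbutanoate | COC(=O)[C@@](O)(C)CCc1cc(O[Si](C(C)C)(C(C)C)C(C)C)ccc1Br | intermediate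
21 | methyl (2R)-2-methyl-6-[(triisopropylsilyl)oxy]-3,4-dihydro-2H-1-benzopyran-2-carboxylate | COC(=O)[C@@]1(C)CCc2cc(O[Si](C(C)C)(C(C)C)C(C)C)ccc2O1 | intermediate
22 | (2R)-2-methyl-6-[(triisopropylsilyl)oxy]-3,4-dihydro-2H-1-benzopyran-2-carbaldehyde | O=C[C@@]1(C)CCc2cc(O[Si](C(C)C)(C(C)C)C(C)C)ccc2O1 | intermediate
23 | triisopropyl({(2R)-2-[(E)-2-iodoethenyl]-2-methyl-3,4-dihydro-2H-1-benzopyran-6-yl}oxy)silane | I/C=C/[C@@]1(C)CCc2cc(O[Si](C(C)C)(C(C)C)C(C)C)ccc2O1 | intermediate
24 | dimethyl[(1E)-2-methyl-4-(2,6,6-trimethylcyclohex-1-en-1-yl)but-1-en-1-yl]alumane | C[Al](C)/C=C(\C)CCC1=C(C)CCCC1(C)C | intermediate (not isolated)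
25 | triisopropyl({(2R)-2-methyl-2-[(1E,3E)-4-methyl-6-(2,6,6-trimethylcyclohex-1-en-1-yl)hexa-1,3-dien-1-yl]-3,4-dihydro-2H-1-benzopyran-6-yl}oxy)silane | CC1=C(CC/C(C)=C/C=C/[C@@]2(C)CCc3cc(O[Si](C(C)C)(C(C)C)C(C)C)ccc3O2)C(C)(C)CCC1 | intermediate
26 | (2R)-2-methyl-2-[(1E,3E)-4-methyl-6-(2,6,6-trimethylcyclohex-1-en-1-yl)hexa-1,3-dien-1-yl]-3,4-dihydro-2H-1-benzopyran-6-ol | CC1=C(CC/C(C)=C/C=C/[C@@]2(C)CCc3cc(O)ccc3O2)C(C)(C)CCC1 | target

## Step count and risks

Total step count: 16. Longest linear sequence: 10 steps (steps 1 to 8, 15 and 16); the chroman branch is 6 steps (steps 9 to 14).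

Steps most likely to fail:

1. Step 3. The cycloaddition of an unactivated 1,1-dialkyl alkene is slow, and at the temperature it needs the closure of the congested ester-carbon to C(CH3)2 bond may lag behind, so that conversion stays low or the diene ester isomerises by sigmatropic hydrogen shift. Fallback: the cycloaddition is given up and the carbocycle is taken from commercial β-cyclocitral (2,6,6-trimethylcyclohex-1-ene-1-carbaldehyde). This fallback does not set out from a numbered compound, since β-cyclocitral replaces compounds 1 to 8; it comes back to the route at alcohol 9 by reduction with NaBH4 and CeCl3·7H2O in MeOH at 0 °C. It makes no new compound (F0).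

2. Step 11. The benzylic Grignard reagent may attack the ester of 18 in competition with epoxide opening, and Wurtz coupling may consume 17 while the Grignard reagent forms. Fallback: the ester is left out of the epoxide and the carboxyl oxidation level is set afterwards. It sets out from Grignard reagent 19 (made from 17 as in step 11) and comes back at 20. Reagent 19 is added with CuI (10 mol%) in THF at −30 °C to commercial (S)-2-methylglycidol, whose hydroxyl has first been deprotonated with i-PrMgCl, which should give (2R)-4-{2-bromo-5-[(triisopropylsilyl)oxy]phenyl}-2-methylbutane-1,2-diol F1. Oxidation of the primary alcohol with TEMPO (cat.), NaOCl (cat.) and NaClO2 in MeCN/phosphate buffer should give (2R)-4-{2-bromo-5-[(triisopropylsilyl)oxy]phenyl}-2-hydroxy-2-methylbutanoic acid F2, and esterification with TMSCHN2 in MeOH/toluene gives 20.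

3. Step 15. Zerovalent palladium may ionise the tertiary allylic aryl ether (C2–O of the chroman) with loss of configuration, or the alkenyl metal may be lost by homocoupling or protonation before it couples. Fallback: a palladium-free Horner–Wadsworth–Emmons union. It sets out from alkyne 14 and aldehyde 22 (step 14 is then not needed) and comes back at 25. Alkyne 14 is methylaluminated as in step 15, and the alanate formed with n-BuLi is trapped with paraformaldehyde to give (2E)-3-methyl-5-(2,6,6-trimethylcyclohex-1-en-1-yl)pent-2-en-1-ol F3. PBr3 in Et2O at 0 °C gives 2-[(3E)-5-bromo-3-methylpent-3-en-1-yl]-1,3,3-trimethylcyclohex-1-ene F4, and heating with P(OEt)3 (Arbuzov reaction) gives diethyl [(2E)-3-methyl-5-(2,6,6-trimethylcyclohex-1-en-1-yl)pent-2-en-1-yl]phosphonate F5. Deprotonation of F5 with NaHMDS in THF at −78 °C and addition of aldehyde 22 should give the (E,E)-diene 25.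

Further compounds
F0 | step 3 | none | none
F1 | step 11 | (2R)-4-{2-bromo-5-[(triisopropylsilyl)oxy]phenyl}-2-methylbutane-1,2-diol | OC[C@@](O)(C)CCc1cc(O[Si](C(C)C)(C(C)C)C(C)C)ccc1Br
F2 | step 11 | (2R)-4-{2-bromo-5-[(triisopropylsilyl)oxy]phenyl}-2-hydroxy-2-methylbutanoic acid | OC(=O)[C@@](O)(C)CCc1cc(O[Si](C(C)C)(C(C)C)C(C)C)ccc1Br
F3 | step 15 | (2E)-3-methyl-5-(2,6,6-trimethylcyclohex-1-en-1-yl)pent-2-en-1-ol | OC/C=C(\C)CCC1=C(C)CCCC1(C)C
F4 | step 15 | 2-[(3E)-5-bromo-3-methylpent-3-en-1-yl]-1,3,3-trimethylcyclohex-1-ene | BrC/C=C(\C)CCC1=C(C)CCCC1(C)C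
F5 | step 15 | diethyl [(2E)-3-methyl-5-(2,6,6-trimethylcyclohex-1-en-1-yl)pent-2-en-1-yl]phosphonate | CCOP(=O)(OCC)C/C=C(\C)CCC1=C(C)CCCC1(C)C
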